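A direct plan would cut the C8–O diaryl ether bond between two preformed flavones: acacetin would be perbenzylated to the dibenzyl ether A1, apigenin benzylated at O7 only to the monobenzyl ether A2, A1 activated at C8–H as the aryliodonium salt A3, its flavonyl group transferred to the 4'-phenoxide of A2 to give the protected biflavone A4, and the benzyl groups removed by hydrogenolysis. Its weakest steps would be:
- the C8–O coupling, because the carbon is flanked by two ortho oxygens, the C8/C6 site selectivity and the choice of the aryl group that is transferred would both be unproven, and no close precedent exists;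
- the mono-benzylation of apigenin, because O7 and O4' differ little in acidity and over-alkylation would cap the phenol needed for the coupling;
- the benzylation and debenzylation steps, which would add length without adding complexity.

The route rests on the polyketide origin of both rings A: in each flavone C5 and C7 are acetate carbonyl carbons, and C8 of the acacetin half is an sp3 methylene in the open chain. The ether oxygen is therefore put on that carbon by a Williamson reaction, and both halves are carried as 4-pyranone-3-carboxylates (ring C preformed, the chain masked). After each lateral carbon has been acetylated, one base treatment closes both rings A by twofold Claisen condensation (C5–C6 and C5''–C6'') and aromatisation. No aryl–oxygen coupling at a hindered carbon occurs, the four phenols are born free so nothing is protected, and O1–C8a fixes the 8-aryloxy pattern.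

Key step: step 6

Remark: compounds 1, 2, 4, 8, 10 and 14 are taken as commercial. Unprimed locants refer to the acacetin half, doubly primed locants to the apigenin half. The target has no stereocentre; the one stereocentre of 15 is racemic and vanishes in step 6.

Step 1
Reactants: 1 4-iodophenol; 2 ethyl 4-chloro-3-oxobutanoate
Product: 3 ethyl 4-(4-iodophenoxy)-3-oxobutanoate
Conditions: NaH (2.2 equiv), THF, 0 °C; 2 added dropwise, 0 °C → rt; 1 M HCl
Reagents that add atoms: none
Why: Williamson ether synthesis; the second equivalent of NaH stores the β-keto ester as its enolate, so the phenoxide should attack only the CH2Cl carbon (SN2) and self-condensation of 2 is held back.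

Step 2
Reactants: 3 ethyl 4-(4-iodophenoxy)-3-oxobutanoate; 4 3-(4-methoxyphenyl)prop-2-ynoic acid
Product: 7 ethyl 2-[(4-iodophenoxy)methyl]-6-(4-methoxyphenyl)-4-oxo-4H-pyran-3-carboxylate, via acid chloride 5 (not isolated), via alkynoyl keto ester 6 (not isolated)
Conditions: 4, (COCl)2 (1.2 equiv), DMF (cat.), CH2Cl2, 0 °C → rt, evaporate; then 3, MgCl2 (1.1 equiv), pyridine (2.2 equiv), CH2Cl2, 0 °C → rt; DMAP (0.2 equiv), rt
Reagents that add atoms: none
Why: C-acylation of the magnesium-chelated β-keto ester enolate by the ynoyl chloride, then 6-endo-dig oxa-Michael addition of the enol oxygen of the aryloxyacetyl ketone to the ynone (the closure known from acetylenic β-diketones and 2-alkynoylphenols), should give the 4-pyranone with the aryloxymethyl group at C2 beside the ester, since only that oxygen can reach the alkyne β-carbon.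

Step 3
Reactants: 7 ethyl 2-[(4-iodophenoxy)methyl]-6-(4-methoxyphenyl)-4-oxo-4H-pyran-3-carboxylate; 8 prop-2-ynoic acid (propiolic acid)
Product: 9 3-[4-({3-(ethoxycarbonyl)-6-(4-methoxyphenyl)-4-oxo-4H-pyran-2-yl}methoxy)phenyl]prop-2-ynoic acid
Conditions: Pd(PPh3)4 (5 mol%), DBU (2.5 equiv), 8 (1.3 equiv), DMSO, rt; aq. HCl to pH 3
Reagents that add atoms: none
Why: Copper-free Sonogashira coupling of the aryl iodide with propiolic acid as its amidinium carboxylate; at room temperature the product acid should not yet decarboxylate, and the ester, pyranone and ether are inert to zerovalent palladium.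

Step 4
Reactants: 9 3-[4-({3-(ethoxycarbonyl)-6-(4-methoxyphenyl)-4-oxo-4H-pyran-2-yl}methoxy)phenyl]prop-2-ynoic acid; 10 ethyl 3-oxobutanoate (ethyl acetoacetate)
Product: 13 ethyl 2-({4-[5-(ethoxycarbonyl)-6-methyl-4-oxo-4H-pyran-2-yl]phenoxy}methyl)-6-(4-methoxyphenyl)-4-oxo-4H-pyran-3-carboxylate, via acid chloride 11 (not isolated), via alkynoyl keto ester 12 (not isolated)
Conditions: 9, 1-chloro-N,N,2-trimethylprop-1-en-1-amine (1.05 equiv), CH2Cl2, 0 °C → rt; then 10 (1.2 equiv), MgCl2 (1.2 equiv), pyridine (2.5 equiv), 0 °C → rt; DMAP (0.2 equiv), rt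
Reagents that add atoms: none
Why: The same pyranone synthesis as in step 2 (neutral acid chloride formation with the α-chloroenamine, because oxalyl chloride could attack the pyranone carbonyl, then magnesium-mediated C-acylation and 6-endo-dig oxa-Michael closure through the acetyl enol oxygen) should place the methyl group at C2 beside the ester.

Step 5
Reactants: 13 ethyl 2-({4-[5-(ethoxycarbonyl)-6-methyl-4-oxo-4H-pyran-2-yl]phenoxy}methyl)-6-(4-methoxyphenyl)-4-oxo-4H-pyran-3-carboxylate; 14 N-methoxy-N-methylacetamide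
Product: 15 ethyl 2-(1-{4-[5-(ethoxycarbonyl)-4-oxo-6-(2-oxopropyl)-4H-pyran-2-yl]phenoxy}-2-oxopropyl)-6-(4-methoxyphenyl)-4-oxo-4H-pyran-3-carboxylate (racemic)
Conditions: LiN(SiMe3)2 (2.4 equiv), THF, –78 °C, 45 min; 14 (3.0 equiv), –78 → 0 °C; sat. aq. NH4Cl; used without delay
Reagents that add atoms: none
Why: Lateral (vinylogous) deprotonation of the CH2OAr and CH3 groups at C2 of the two 4-pyranone-3-carboxylates and C-acylation of the extended enolates by the N-methoxy-N-methylamide, whose chelated tetrahedral adducts persist until work-up so that neither over-addition nor quenching by the more acidic product occurs; the new stereocentre at the aryloxy-bearing carbon forms as a racemate and is destined to become aromatic C8.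

Step 6
Reactants: 15 ethyl 2-(1-{4-[5-(ethoxycarbonyl)-4-oxo-6-(2-oxopropyl)-4H-pyran-2-yl]phenoxy}-2-oxopropyl)-6-(4-methoxyphenyl)-4-oxo-4H-pyran-3-carboxylate
Product: 16 5,7-dihydroxy-8-[4-(5,7-dihydroxy-4-oxo-4H-chromen-2-yl)phenoxy]-2-(4-methoxyphenyl)-4H-chromen-4-one (target)
Conditions: LiN(iPr)2 (6.5 equiv), THF, –78 → 0 °C (15 added to the base); 1 M HCl
Reagents that add atoms: none
Why: Twofold intramolecular Claisen (Dieckmann-type) condensation with aromatisation, the ring-forming step of phloroglucinol biosynthesis run on two pyranone-masked chains: in each half the base first removes the most acidic proton on the lateral carbon (between the new ketone and pyranone C2), then a methyl proton, and the terminal carbanion of this dianion attacks the ester carbonyl on the neighbouring pyranone C3, ethoxide leaves and enolisation of the cyclohexenedione gives the resorcinol ring. The closest known reactions are the base-induced closure of 2-(2-oxopropyl)benzoates to naphthalene-1,3-diols and the Claisen folding of pyranone models of polyketides. Both rings A are closed in the same 6-exo-trig mode by forming C5–C6 and C5''–C6''; no stereocentre is created, and the sp3 stereocentre of 15 becomes aromatic C8. The step needs C- over O-acylation and attack on the ester only: O-acylation to the enol lactone is reversible under ethoxide whereas C-acylation ends in an aromatic diphenoxide, and the pyranone carbonyl cannot be reached without a bridgehead double bond. The 8-aryloxy (not 6-aryloxy) pattern is secured because the O1–C8a bond already exists in the pyranone, so the ambiguity of closing a flavone onto a symmetrical 2-aryloxyphloroglucinol (and Wessely–Moser equilibration) never arises.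

Compound list
1 | 4-iodophenol | Oc1ccc(I)cc1 | starting material
2 | ethyl 4-chloro-3-oxobutanoate | CCOC(=O)CC(=O)CCl | starting material
3 | ethyl 4-(4-iodophenoxy)-3-oxobutanoate | CCOC(=O)CC(=O)COc1ccc(I)cc1 | intermediate
4 | 3-(4-methoxyphenyl)prop-2-ynoic acid | COc1ccc(C#CC(=O)O)cc1 | starting material
5 | 3-(4-methoxyphenyl)prop-2-ynoyl chloride | COc1ccc(C#CC(=O)Cl)cc1 | intermediate (not isolated)
6 | ethyl 2-[(4-iodophenoxy)acetyl]-5-(4-methoxyphenyl)-3-oxopent-4-ynoate | CCOC(=O)C(C(=O)COc1ccc(I)cc1)C(=O)C#Cc1ccc(OC)cc1 | intermediate (not isolated)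
7 | ethyl 2-[(4-iodophenoxy)methyl]-6-(4-methoxyphenyl)-4-oxo-4H-pyran-3-carboxylate | CCOC(=O)c1c(COc2ccc(I)cc2)oc(-c2ccc(OC)cc2)cc1=O | intermediate
8 | prop-2-ynoic acid | C#CC(=O)O | starting material
9 | 3-[4-({3-(ethoxycarbonyl)-6-(4-methoxyphenyl)-4-oxo-4H-pyran-2-yl}methoxy)phenyl]prop-2-ynoic acid | CCOC(=O)c1c(COc2ccc(C#CC(=O)O)cc2)oc(-c2ccc(OC)cc2)cc1=O | intermediate
10 | ethyl 3-oxobutanoate | CCOC(=O)CC(C)=O | starting material
11 | ethyl 2-{[4-(3-chloro-3-oxoprop-1-yn-1-yl)phenoxy]methyl}-6-(4-methoxyphenyl)-4-oxo-4H-pyran-3-carboxylate | CCOC(=O)c1c(COc2ccc(C#CC(=O)Cl)cc2)oc(-c2ccc(OC)cc2)cc1=O | intermediate (not isolated)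
12 | ethyl 2-acetyl-5-[4-({3-(ethoxycarbonyl)-6-(4-methoxyphenyl)-4-oxo-4H-pyran-2-yl}methoxy)phenyl]-3-oxopent-4-ynoate | CCOC(=O)C(C(C)=O)C(=O)C#Cc1ccc(OCc2oc(-c3ccc(OC)cc3)cc(=O)c2C(=O)OCC)cc1 | intermediate (not isolated)
13 | ethyl 2-({4-[5-(ethoxycarbonyl)-6-methyl-4-oxo-4H-pyran-2-yl]phenoxy}methyl)-6-(4-methoxyphenyl)-4-oxo-4H-pyran-3-carboxylate | CCOC(=O)c1c(COc2ccc(-c3cc(=O)c(C(=O)OCC)c(C)o3)cc2)oc(-c2ccc(OC)cc2)cc1=O | intermediate
14 | N-methoxy-N-methylacetamide | CC(=O)N(C)OC | starting material
15 | ethyl 2-(1-{4-[5-(ethoxycarbonyl)-4-oxo-6-(2-oxopropyl)-4H-pyran-2-yl]phenoxy}-2-oxopropyl)-6-(4-methoxyphenyl)-4-oxo-4H-pyran-3-carboxylate (racemic) | CCOC(=O)c1c(C(Oc2ccc(-c3cc(=O)c(C(=O)OCC)c(CC(C)=O)o3)cc2)C(C)=O)oc(-c2ccc(OC)cc2)cc1=O | intermediate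
16 | 5,7-dihydroxy-8-[4-(5,7-dihydroxy-4-oxo-4H-chromen-2-yl)phenoxy]-2-(4-methoxyphenyl)-4H-chromen-4-one | COc1ccc(-c2cc(=O)c3c(O)cc(O)c(Oc4ccc(-c5cc(=O)c6c(O)cc(O)cc6o5)cc4)c3o2)cc1 | target

Total step count: 6. Longest linear sequence: 6 (1 → 3 → 7 → 9 → 13 → 15 → 16).

Steps most likely to fail

Step 6. The methyl-ketone dianions may not form cleanly beside the far more acidic lateral C–H, so that O-acylation to enol lactones or amide attack on the pyranones outruns the C–C closure; the half-folded polyanion may also precipitate before the second ring closes. The fallback would close the rings at C7–C8 instead, with the acidic lateral carbon as the nucleophile, and would set out from 13. Cleavage of both ethyl esters with Me3SnOH (1,2-dichloroethane, 80 °C) would give the bis(pyranone-3-carboxylic acid) F1. Activation with 1,1'-carbonyldiimidazole would give the bis(acyl imidazolide) F2 (not isolated), and C-acylation of Mg(O2CCH2CO2Et)2 with decarboxylation would give the bis(β-keto ester) F3. Cs2CO3 in MeCN at 60 °C should then let each lateral carbanion attack the side-chain ester (Dieckmann condensation, 6-exo-trig) and aromatise, which comes back to the route at 16.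

Step 5. The stabilised lateral anions may add too slowly to the amide or be acylated at the pyranone oxygen, and the hindered aryloxy-bearing carbanion may lag behind the methyl-derived one, leaving mono-acetylated material. The fallback would replace the anionic acylation by a neutral condensation and would set out from 13. N,N-Dimethylacetamide dimethyl acetal (toluene, 100 °C) would condense with both activated lateral C–H groups to give the bis(enaminone) F4, and mild aqueous acid (AcOH, H2O, THF, rt) would hydrolyse both enamines to the methyl ketones, which comes back to the route at 15.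

Step 2 (step 4 is the same reaction type). The enolate may be acylated at oxygen, pyridine may add to the ynoyl chloride, or the ring may close in the 5-exo mode to a 2-arylidenefuran-3(2H)-one. The fallback would build the pyranone from an aroylketene and an enamine, through a tricarbonyl intermediate that has no alkyne and can only close to the six-membered ring; it would set out from 3. Morpholine (cat. TsOH, toluene, water removal) would give the enamino ester F5. The acyl dioxanedione F6 (from 2,2-dimethyl-1,3-dioxane-4,6-dione, 4-methoxybenzoyl chloride and pyridine) would lose acetone and CO2 on heating in toluene to give the aroylketene F7. This would C-acylate F5 to the acylated enaminone F8, and ring closure with loss of morpholine (TsOH) would come back to the route at 7.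

Further compounds
F1 | step 6 | 2-{[4-(5-carboxy-6-methyl-4-oxo-4H-pyran-2-yl)phenoxy]methyl}-6-(4-methoxyphenyl)-4-oxo-4H-pyran-3-carboxylic acid | OC(=O)c1c(COc2ccc(-c3cc(=O)c(C(=O)O)c(C)o3)cc2)oc(-c2ccc(OC)cc2)cc1=O
F2 | step 6 | 3-(imidazol-1-ylcarbonyl)-2-({4-[5-(imidazol-1-ylcarbonyl)-6-methyl-4-oxo-4H-pyran-2-yl]phenoxy}methyl)-6-(4-methoxyphenyl)-4H-pyran-4-one | O=C(c1c(COc2ccc(-c3cc(=O)c(C(=O)n4ccnc4)c(C)o3)cc2)oc(-c2ccc(OC)cc2)cc1=O)n1ccnc1
F3 | step 6 | ethyl 3-[2-({4-[5-(3-ethoxy-3-oxopropanoyl)-6-methyl-4-oxo-4H-pyran-2-yl]phenoxy}methyl)-6-(4-methoxyphenyl)-4-oxo-4H-pyran-3-yl]-3-oxopropanoate | CCOC(=O)CC(=O)c1c(COc2ccc(-c3cc(=O)c(C(=O)CC(=O)OCC)c(C)o3)cc2)oc(-c2ccc(OC)cc2)cc1=O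
F4 | step 5 | ethyl 2-[2-(dimethylamino)-1-{4-[6-(2-(dimethylamino)prop-1-en-1-yl)-5-(ethoxycarbonyl)-4-oxo-4H-pyran-2-yl]phenoxy}prop-1-en-1-yl]-6-(4-methoxyphenyl)-4-oxo-4H-pyran-3-carboxylate | CCOC(=O)c1c(C(Oc2ccc(-c3cc(=O)c(C(=O)OCC)c(C=C(C)N(C)C)o3)cc2)=C(C)N(C)C)oc(-c2ccc(OC)cc2)cc1=O
F5 | step 2 | ethyl 4-(4-iodophenoxy)-3-(morpholin-4-yl)but-2-enoate | CCOC(=O)C=C(COc1ccc(I)cc1)N1CCOCC1
F6 | step 2 | 5-[hydroxy(4-methoxyphenyl)methylidene]-2,2-dimethyl-1,3-dioxane-4,6-dione | COc1ccc(C(O)=C2C(=O)OC(C)(C)OC2=O)cc1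
F7 | step 2 | 3-(4-methoxyphenyl)-3-oxoprop-1-en-1-one, (4-methoxybenzoyl)ketene | COc1ccc(C(=O)C=C=O)cc1
F8 | step 2 | ethyl 2-[2-(4-iodophenoxy)-1-(morpholin-4-yl)ethylidene]-5-(4-methoxyphenyl)-3,5-dioxopentanoate | CCOC(=O)C(C(=O)CC(=O)c1ccc(OC)cc1)=C(COc1ccc(I)cc1)N1CCOCC1
A1 | direct plan | 5,7-bis(benzyloxy)-2-(4-methoxyphenyl)-4H-chromen-4-one | COc1ccc(-c2cc(=O)c3c(OCc4ccccc4)cc(OCc4ccccc4)cc3o2)cc1
A2 | direct plan | 7-(benzyloxy)-5-hydroxy-2-(4-hydroxyphenyl)-4H-chromen-4-one | O=c1cc(-c2ccc(O)cc2)oc2cc(OCc3ccccc3)cc(O)c12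
A3 | direct plan | [5,7-bis(benzyloxy)-2-(4-methoxyphenyl)-4-oxo-4H-chromen-8-yl](2,4,6-trimethoxyphenyl)iodonium 4-methylbenzenesulfonate | COc1ccc(-c2cc(=O)c3c(OCc4ccccc4)cc(OCc4ccccc4)c([I+]c4c(OC)cc(OC)cc4OC)c3o2)cc1.Cc1ccc(S(=O)(=O)[O-])cc1
A4 | direct plan | 5,7-bis(benzyloxy)-8-{4-[7-(benzyloxy)-5-hydroxy-4-oxo-4H-chromen-2-yl]phenoxy}-2-(4-methoxyphenyl)-4H-chromen-4-one | COc1ccc(-c2cc(=O)c3c(OCc4ccccc4)cc(OCc4ccccc4)c(Oc4ccc(-c5cc(=O)c6c(O)cc(OCc7ccccc7)cc6o5)cc4)c3o2)cc1
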